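## The problem

Glyinflanin C (14) is a dibenzoylmethane in which a three-carbon 1,3-dione chain joins ring B, a 4-hydroxy-3-(3-methylbut-2-enyl)phenyl group, to ring A, the benzene ring of a 7-hydroxy-2,2-dimethyl-2H-chromene that carries the chain at C6. There is no stereocentre, so every difficulty is one of position and of functional-group tolerance. The pyran must be fused linearly through C4a and C8a, with the acyl group on C6 and the hydroxyl on C7, whereas resorcinol ketones with a free, hydrogen-bonded ortho hydroxyl tend to annulate at the carbon between the two oxygens (C8) and give the angular isomer. On ring B the prenyl group must sit on carbon, ortho to the hydroxyl, and not on oxygen. The finished molecule tolerates little: acid turns the 2-hydroxyaryl 1,3-diketone into a flavone, closes the prenyl phenol to a chroman and attacks the C3=C4 double bond; hot alkali splits the diketone by retro-Claisen cleavage; hydrogenation is excluded by the two alkenes, the prenyl double bond and C3=C4. Protecting groups therefore have to leave with fluoride, and the diketone has to be made without strong acid or strong base. The feature that opens a short route is the position of C4a: it is ortho to C8a (which bears the pyran oxygen O1), para to the C7 oxygen and only meta to the C6 carbonyl. It is thus a nucleophilic arene carbon that an alkyne hung on O1 through the gem-dimethyl carbon C2 can reach, the alkyne terminus becoming C4.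

## Retrosynthesis

The two O–Si bonds of the bis-silyl ether 13 are cut last. Silyl ethers are the only phenol protection that leaves with buffered fluoride, which spares the chromene, the prenyl group and the hydroxyaryl diketone; acetals or benzyl ethers would need acid or hydrogen. The silyl group on the C7 oxygen is triisopropylsilyl because it also has a steering role one step earlier. The one on ring B is tert-butyldimethylsilyl because it arrives with the acyl donor.

In 13 the C4–C4a bond is cut, which opens the pyran to the aryl 2-methylbut-3-yn-2-yl ether 12. The neighbouring cuts are less attractive. Cutting O1–C2 asks for a C-prenylated ring A and an oxidant that must ignore ring B. Cutting O1–C8a asks for a halogenated arene and a cis alkene. The C4–C4a cut instead places the pyran carbons on the resorcinol oxygen that is easiest to alkylate selectively. Compound 12 has the same atoms as 13 and one ring fewer. The forward reaction must be a 6-endo-dig hydroarylation by monovalent gold at the ring carbon para to the silyloxy group, and it must leave the diketone and the prenyl alkene alone. The closure is placed after the diketone is built so that the acid-sensitive chromene does not pass through the Lewis-acidic acylation; the terminal alkyne is inert there.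

In 12 the bond between the central methylene carbon and the ring B carbonyl is cut, giving methyl ketone 5 and aroyl chloride 11. The opposite cut would need a 2,4-dioxygenated benzoyl donor and a prenylated acetophenone, neither of which is as accessible. The classical Baker–Venkataraman acyl shift would deliver a free, chelated C7 hydroxyl, which is exactly what the ring closure must avoid. The forward reaction is a C-acylation by soft enolisation, because a strong amide base would threaten the terminal alkyne C–H and invite silyl migration.

Ketone 5 is traced by an O–Si cut to phenol 4, and 4 by an O–C cut to 2,4-dihydroxyacetophenone (1) and 2-methylbut-3-yn-2-ol (2), activated in the flask as its trifluoroacetate 3. The 4-hydroxyl of 1 is the more acidic and the only unchelated one, so the order alkylation-then-silylation needs no extra protection.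

Acid chloride 11 comes from the silyl ester 10 under neutral conditions, 10 from hydroxy acid 9, 9 from ester 8, and 8 by an aryl C–C cut from methyl 4-hydroxybenzoate (6) and 1-bromo-3-methylbut-2-ene (7). The para position of 6 is blocked, so C-alkylation can only occur ortho to the hydroxyl.

## Roads not taken

Alternative 1: Ring A itself is taken apart at C6–C7, back to the dioxinone-capped open chain (5Z)-1-[4-(tert-butyldimethylsilyloxy)-3-(3-methylbut-2-enyl)phenyl]-6-(2,2-dimethyl-4-oxo-4H-1,3-dioxin-6-yl)-9-methyldeca-5,8-diene-1,3-dione (A1). On heating, A1 would lose acetone to give an acylketene. The enolisable C6 carbon would attack the ketene carbon across the cis alkene, and tautomerisation would give the resorcinol 1-[4-(tert-butyldimethylsilyloxy)-3-(3-methylbut-2-enyl)phenyl]-3-[2,4-dihydroxy-5-(3-methylbut-2-enyl)phenyl]propane-1,3-dione (A2).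
- Merits: the substitution pattern of ring A is written into the chain, and the later pyran closure has only one phenol next to the prenyl group. The linear fusion is therefore certain, which is better than what the chosen plan can promise.
- Weak points: A1 is a long polycarbonyl chain with a skipped cis enone that can slip into conjugation. The acylketene can be caught by the enol oxygen of the diketone instead of by carbon. A2 still needs an oxidative pyran closure in the presence of a second prenyl arene, and then a desilylation.
- Comparison: the chosen plan sets against the better positional certainty two purchased benzene rings, nine steps in all and no oxidant.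

Alternative 2: The pyran is cut at O1–C8a, back to 4-fluoro-5-[(1Z)-3-hydroxy-3-methylbut-1-enyl]-2-(methoxymethoxy)benzaldehyde (A3). With KOtBu the tertiary alkoxide of A3 would displace the fluoride para to the formyl group, giving 7-(methoxymethoxy)-2,2-dimethyl-2H-chromene-6-carbaldehyde (A4).
- Merits: the positions of fluorine and side chain in A3 leave no second site, so aldehyde A4 can only be the linear chromene, and no metal catalyst is involved. In this respect the road is superior.
- Weak points: A3 costs a halogenation, an alkyne coupling and a cis-selective semihydrogenation. The diketone must then be grown from A4 by aldol addition and oxidation. The methoxymethyl ether that A4 carries has to leave with acid at the very end, where the chromene, the prenyl phenol and the hydroxyaryl diketone are all acid-sensitive.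
- Comparison: against the regiochemical certainty of A4 the chosen plan sets a shorter sequence, a one-step diketone synthesis and a fluoride end-game.

Alternative 3: Ring B is built instead of bought. The diene (1E,3Z)-1-methoxy-7-methyl-3-(trimethylsilyloxy)octa-1,3,6-triene (A5) and the ynone (1E)-1-methoxy-1-[7-(methoxymethoxy)-2,2-dimethyl-2H-chromen-6-yl]pent-1-en-4-yn-3-one (A6) would undergo (4+2) cycloaddition and lose methanol. The product would be (2E)-1-[4-hydroxy-3-(3-methylbut-2-enyl)phenyl]-3-methoxy-3-[7-(methoxymethoxy)-2,2-dimethyl-2H-chromen-6-yl]prop-2-en-1-one (A7).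
- Merits: the prenyl group is placed ortho to the hydroxyl by construction. This avoids the C-prenylation of a phenoxide, the weakest ordinary step of the chosen plan.
- Weak points: the key step is spent on the simple ring. The chromene of A6 must be made beforehand, so the harder linear-fusion problem stays unsolved. A5 is a hydrolytically fragile silyl enol ether and A6 a doubly activated acceptor. A7 needs acid twice, for the enol ether and for the acetal.
- Comparison: the chosen plan accepts a modest C-prenylation on a cheap ester in its first ring B step and keeps acid out of the late stages.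

Key step: step 8

Remark on the chemistry: the 1,3-diketones 12, 13 and 14 are drawn and named in the diketo form; each should exist largely as its chelated enol, which changes no step.

## Steps

Step 1
Reactants: 1 2,4-dihydroxyacetophenone; 2 2-methylbut-3-yn-2-ol
Product: 4 1-[2-hydroxy-4-(2-methylbut-3-yn-2-yloxy)phenyl]ethanone, via 2-methylbut-3-yn-2-yl trifluoroacetate 3 (not isolated)
Conditions: 2, (CF3CO)2O, DBU, MeCN, −5 °C; then added to 1, DBU, CuCl2·2H2O (0.1 mol %), MeCN, 0 °C
Reagents that add atoms: trifluoroacetic anhydride, O=C(OC(=O)C(F)(F)F)C(F)(F)F (its trifluoroacetyl group is carried only by intermediate 3 and is lost again on the way to 4)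
Why: Copper-catalysed propargylic etherification of a phenol with a tertiary propargylic trifluoroacetate; only the unchelated, more acidic 4-hydroxyl is deprotonated by DBU, and the reaction runs at 0 °C, far below the onset of Claisen rearrangement.

Step 2
Reactants: 4 1-[2-hydroxy-4-(2-methylbut-3-yn-2-yloxy)phenyl]ethanone
Product: 5 1-[4-(2-methylbut-3-yn-2-yloxy)-2-(triisopropylsilyloxy)phenyl]ethanone
Conditions: TIPSOTf, 2,6-lutidine, CH2Cl2, 0 °C → rt
Reagents that add atoms: triisopropylsilyl trifluoromethanesulfonate, CC(C)[Si](C(C)C)(C(C)C)OS(=O)(=O)C(F)(F)F
Why: Silylation of a hindered, hydrogen-bonded phenol with a silyl triflate and a hindered pyridine base, which does not enolise the methyl ketone; the large silyl group breaks the chelate, shields the flanking ring carbon and resists O-to-O migration.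

Step 3
Reactants: 6 methyl 4-hydroxybenzoate; 7 1-bromo-3-methylbut-2-ene
Product: 8 methyl 4-hydroxy-3-(3-methylbut-2-enyl)benzoate
Conditions: NaH, toluene, 0 °C; then 7, rt
Reagents that add atoms: none
Why: Ortho C-alkylation of a tight sodium phenoxide ion pair in a non-polar solvent; the para position is blocked by the ester, and direct displacement at the primary carbon of the bromide gives the linear prenyl group.

Step 4
Reactants: 8 methyl 4-hydroxy-3-(3-methylbut-2-enyl)benzoate
Product: 9 4-hydroxy-3-(3-methylbut-2-enyl)benzoic acid
Conditions: NaOH, MeOH–H2O, 65 °C; then 1 M HCl, 0 °C, to pH 3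
Reagents that add atoms: sodium hydroxide, [Na+].[OH-]
Why: Ester saponification by acyl–oxygen cleavage; the phenoxide slows but does not stop it, and the brief cold acidification is too mild to close the prenyl phenol to a chroman.

Step 5
Reactants: 9 4-hydroxy-3-(3-methylbut-2-enyl)benzoic acid
Product: 10 tert-butyldimethylsilyl 4-(tert-butyldimethylsilyloxy)-3-(3-methylbut-2-enyl)benzoate
Conditions: TBSCl (2.5 equiv), imidazole, DMF, rt
Reagents that add atoms: tert-butyldimethylsilyl chloride, CC(C)(C)[Si](C)(C)Cl
Why: Imidazole-mediated silylation of both the phenol and the carboxylic acid; the silyl ester is kept on purpose as a neutral precursor of the acid chloride.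

Step 6
Reactants: 10 tert-butyldimethylsilyl 4-(tert-butyldimethylsilyloxy)-3-(3-methylbut-2-enyl)benzoate
Product: 11 4-(tert-butyldimethylsilyloxy)-3-(3-methylbut-2-enyl)benzoyl chloride
Conditions: (COCl)2, DMF (cat.), CH2Cl2, 0 °C → rt; evaporated and used crude
Reagents that add atoms: oxalyl chloride, O=C(Cl)C(=O)Cl
Why: Conversion of a silyl ester into an acid chloride by the chloroiminium salt formed from DMF and oxalyl chloride; the silicon leaves as the silyl chloride and no HCl is formed, so the prenyl alkene and the aryl silyl ether are spared.

Step 7
Reactants: 5 1-[4-(2-methylbut-3-yn-2-yloxy)-2-(triisopropylsilyloxy)phenyl]ethanone; 11 4-(tert-butyldimethylsilyloxy)-3-(3-methylbut-2-enyl)benzoyl chloride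
Product: 12 1-[4-(tert-butyldimethylsilyloxy)-3-(3-methylbut-2-enyl)phenyl]-3-[4-(2-methylbut-3-yn-2-yloxy)-2-(triisopropylsilyloxy)phenyl]propane-1,3-dione
Conditions: MgBr2·OEt2 (2.5 equiv), i-Pr2NEt (3 equiv), CH2Cl2, rt; cold aq. citric acid work-up
Reagents that add atoms: none
Why: C-acylation of a ketone by soft enolisation: coordination to MgBr2 makes the methyl ketone acidic enough for an amine base, the magnesium enolate is acylated on carbon, and the product is held as its magnesium diketonate, which blocks a second acylation. No strong base is present, so the alkyne C–H and both silyl ethers stay untouched.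

Step 8
Reactants: 12 1-[4-(tert-butyldimethylsilyloxy)-3-(3-methylbut-2-enyl)phenyl]-3-[4-(2-methylbut-3-yn-2-yloxy)-2-(triisopropylsilyloxy)phenyl]propane-1,3-dione
Product: 13 1-[4-(tert-butyldimethylsilyloxy)-3-(3-methylbut-2-enyl)phenyl]-3-[2,2-dimethyl-7-(triisopropylsilyloxy)-2H-chromen-6-yl]propane-1,3-dione
Conditions: Ph3PAuNTf2 (5 mol %), CH2Cl2, rt
Reagents that add atoms: none
Why: The cationic monovalent gold complex binds the terminal alkyne of 12 and makes it electrophilic; the ring A carbon ortho to the ether oxygen and para to the silyloxy group attacks the terminal alkyne carbon, forming C4–C4a and an arenium vinylgold species. Loss of the ring proton and protodeauration give the C3=C4 double bond of 13 and return the catalyst. The closest known reaction type is the gold-catalysed intramolecular hydroarylation of aryl 1,1-dimethylpropargyl ethers to 2H-chromenes. The pyran ring closes in the 6-endo-dig mode: the short O–CMe2 tether holds the alkyne terminus over the ortho carbon, and the propargylic oxygen disfavours positive charge at the internal carbon that 5-exo attack would need. No stereocentre is formed. The step needs closure at the future C4a and not at the carbon between the two oxygens: both are meta to the acyl group, but C4a is para to the silyloxy donor and unhindered, whereas the other carbon is flanked by the triisopropylsilyl ether. Silylation has also removed the hydrogen-bond chelate that sends free 2-hydroxyaryl ketones to the angular position. It also needs the alkyne to react in preference to the prenyl alkene and the enolised diketone, which the much stronger activation of alkynes by monovalent gold at room temperature should secure, helped by the gem-dimethyl group that favours the folded conformer.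

Step 9
Reactants: 13 1-[4-(tert-butyldimethylsilyloxy)-3-(3-methylbut-2-enyl)phenyl]-3-[2,2-dimethyl-7-(triisopropylsilyloxy)-2H-chromen-6-yl]propane-1,3-dione
Product: 14 Glyinflanin C, 1-[4-hydroxy-3-(3-methylbut-2-enyl)phenyl]-3-(7-hydroxy-2,2-dimethyl-2H-chromen-6-yl)propane-1,3-dione
Conditions: Bu4NF (2.5 equiv), AcOH (2.5 equiv), THF, 0 °C
Reagents that add atoms: none
Why: Fluoride cleavage of both aryl silyl ethers, driven by the Si–F bond; acetic acid buffers the liberated phenoxides so that neither retro-Claisen cleavage nor acid-type cyclisation of the hydroxyaryl diketone or the prenyl phenol can set in.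

## Compound list

1 | 2,4-dihydroxyacetophenone | CC(=O)c1ccc(O)cc1O | starting material
2 | 2-methylbut-3-yn-2-ol | CC(C)(O)C#C | starting material
3 | 2-methylbut-3-yn-2-yl trifluoroacetate | C#CC(C)(C)OC(=O)C(F)(F)F | intermediate
4 | 1-[2-hydroxy-4-(2-methylbut-3-yn-2-yloxy)phenyl]ethanone | C#CC(C)(C)Oc1ccc(C(C)=O)c(O)c1 | intermediate
5 | 1-[4-(2-methylbut-3-yn-2-yloxy)-2-(triisopropylsilyloxy)phenyl]ethanone | C#CC(C)(C)Oc1ccc(C(C)=O)c(O[Si](C(C)C)(C(C)C)C(C)C)c1 | intermediate
6 | methyl 4-hydroxybenzoate | COC(=O)c1ccc(O)cc1 | starting material
7 | 1-bromo-3-methylbut-2-ene | CC(C)=CCBr | starting material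
8 | methyl 4-hydroxy-3-(3-methylbut-2-enyl)benzoate | COC(=O)c1ccc(O)c(CC=C(C)C)c1 | intermediate
9 | 4-hydroxy-3-(3-methylbut-2-enyl)benzoic acid | OC(=O)c1ccc(O)c(CC=C(C)C)c1 | intermediate
10 | tert-butyldimethylsilyl 4-(tert-butyldimethylsilyloxy)-3-(3-methylbut-2-enyl)benzoate | CC(C)=CCc1cc(C(=O)O[Si](C)(C)C(C)(C)C)ccc1O[Si](C)(C)C(C)(C)C | intermediate
11 | 4-(tert-butyldimethylsilyloxy)-3-(3-methylbut-2-enyl)benzoyl chloride | CC(C)=CCc1cc(C(=O)Cl)ccc1O[Si](C)(C)C(C)(C)C | intermediate
12 | 1-[4-(tert-butyldimethylsilyloxy)-3-(3-methylbut-2-enyl)phenyl]-3-[4-(2-methylbut-3-yn-2-yloxy)-2-(triisopropylsilyloxy)phenyl]propane-1,3-dione | C#CC(C)(C)Oc1ccc(C(=O)CC(=O)c2ccc(O[Si](C)(C)C(C)(C)C)c(CC=C(C)C)c2)c(O[Si](C(C)C)(C(C)C)C(C)C)c1 | intermediate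
13 | 1-[4-(tert-butyldimethylsilyloxy)-3-(3-methylbut-2-enyl)phenyl]-3-[2,2-dimethyl-7-(triisopropylsilyloxy)-2H-chromen-6-yl]propane-1,3-dione | CC(C)[Si](C(C)C)(C(C)C)Oc1cc2OC(C)(C)C=Cc2cc1C(=O)CC(=O)c1ccc(O[Si](C)(C)C(C)(C)C)c(CC=C(C)C)c1 | intermediate
14 | Glyinflanin C, 1-[4-hydroxy-3-(3-methylbut-2-enyl)phenyl]-3-(7-hydroxy-2,2-dimethyl-2H-chromen-6-yl)propane-1,3-dione | CC(C)=CCc1cc(C(=O)CC(=O)c2cc3c(cc2O)OC(C)(C)C=C3)ccc1O | target

## Step count and risks

Total: 9 steps. Longest linear sequence: 7 steps (steps 3, 4, 5, 6, 7, 8, 9); the ring A branch (steps 1 and 2) joins at step 7.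

Step 8 (key step). Most likely to go wrong:
- partial ring closure at the crowded carbon between the two oxygens, which would give the angular chromene;
- stalling of the catalysis, because the enolised diketone or traces of water take up the cationic gold, the latter by alkyne hydration.

Fallback: the ring is closed before the diketone exists and without a π-acid. Setting out from 5, heating in N,N-diethylaniline at about 180 °C should bring about the aryl propargyl Claisen rearrangement, a 1,5-hydrogen shift and an oxa-6π electrocyclisation, giving 1-[2,2-dimethyl-7-(triisopropylsilyloxy)-2H-chromen-6-yl]ethanone F1. The bulky silyl ether should again disfavour the crowded ortho carbon, and any angular isomer can be removed at the stage of this small ketone. Acylation of F1 with 11 under the conditions of step 7, whose mild Lewis acid MgBr2 the 2,2-dimethylchromene should tolerate, returns to the route at 13.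

Step 7. Most likely to go wrong:
- acylation on the enolate oxygen or a second acylation of the product;
- slow enolisation of the hindered ortho-silyloxy ketone, so that the acid chloride is lost to hydrolysis.

Fallback: the diketone is reached by aldol addition and oxidation. Setting out from 11 and 5, reduction of 11 with LiAlH(OtBu)3 in THF at −78 °C gives 4-(tert-butyldimethylsilyloxy)-3-(3-methylbut-2-enyl)benzaldehyde F2. Addition of the lithium enolate of 5 (LiN(SiMe3)2, 1 equiv, THF, −78 °C) gives racemic 3-[4-(tert-butyldimethylsilyloxy)-3-(3-methylbut-2-enyl)phenyl]-3-hydroxy-1-[4-(2-methylbut-3-yn-2-yloxy)-2-(triisopropylsilyloxy)phenyl]propan-1-one F3. Oxidation of F3 with 2-iodoxybenzoic acid in warm ethyl acetate returns to the route at 12.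

Step 3. Most likely to go wrong:
- alkylation on oxygen instead of carbon;
- a second C-alkylation at the other ortho position.

Both would lower the throughput of the ring B branch. Fallback: the prenyl group is delivered by a sigmatropic shift. Setting out from 6 and 2, etherification under the conditions of step 1 (through 3) gives methyl 4-(2-methylbut-3-yn-2-yloxy)benzoate F4. Semihydrogenation (H2, Pd/CaCO3 poisoned with Pb(OAc)2, quinoline) gives methyl 4-(2-methylbut-3-en-2-yloxy)benzoate F5. Aromatic Claisen rearrangement of F5 in hot N,N-diethylaniline moves the allyl unit to the ortho carbon with allylic transposition and returns to the route at 8.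

## Further compounds

F1 | step 8 | 1-[2,2-dimethyl-7-(triisopropylsilyloxy)-2H-chromen-6-yl]ethanone | CC(=O)c1cc2C=CC(C)(C)Oc2cc1O[Si](C(C)C)(C(C)C)C(C)C
F2 | step 7 | 4-(tert-butyldimethylsilyloxy)-3-(3-methylbut-2-enyl)benzaldehyde | CC(C)=CCc1cc(C=O)ccc1O[Si](C)(C)C(C)(C)C
F3 | step 7 | racemic 3-[4-(tert-butyldimethylsilyloxy)-3-(3-methylbut-2-enyl)phenyl]-3-hydroxy-1-[4-(2-methylbut-3-yn-2-yloxy)-2-(triisopropylsilyloxy)phenyl]propan-1-one | C#CC(C)(C)Oc1ccc(C(=O)CC(O)c2ccc(O[Si](C)(C)C(C)(C)C)c(CC=C(C)C)c2)c(O[Si](C(C)C)(C(C)C)C(C)C)c1
F4 | step 3 | methyl 4-(2-methylbut-3-yn-2-yloxy)benzoate | COC(=O)c1ccc(OC(C)(C)C#C)cc1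
F5 | step 3 | methyl 4-(2-methylbut-3-en-2-yloxy)benzoate | COC(=O)c1ccc(OC(C)(C)C=C)cc1
A1 | alternative 1 | (5Z)-1-[4-(tert-butyldimethylsilyloxy)-3-(3-methylbut-2-enyl)phenyl]-6-(2,2-dimethyl-4-oxo-4H-1,3-dioxin-6-yl)-9-methyldeca-5,8-diene-1,3-dione | CC(C)=CC/C(C1=CC(=O)OC(C)(C)O1)=C/CC(=O)CC(=O)c1ccc(O[Si](C)(C)C(C)(C)C)c(CC=C(C)C)c1
A2 | alternative 1 | 1-[4-(tert-butyldimethylsilyloxy)-3-(3-methylbut-2-enyl)phenyl]-3-[2,4-dihydroxy-5-(3-methylbut-2-enyl)phenyl]propane-1,3-dione | CC(C)=CCc1cc(C(=O)CC(=O)c2ccc(O[Si](C)(C)C(C)(C)C)c(CC=C(C)C)c2)c(O)cc1O
A3 | alternative 2 | 4-fluoro-5-[(1Z)-3-hydroxy-3-methylbut-1-enyl]-2-(methoxymethoxy)benzaldehyde | COCOc1cc(F)c(/C=C\C(C)(C)O)cc1C=O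
A4 | alternative 2 | 7-(methoxymethoxy)-2,2-dimethyl-2H-chromene-6-carbaldehyde | COCOc1cc2OC(C)(C)C=Cc2cc1C=O
A5 | alternative 3 | (1E,3Z)-1-methoxy-7-methyl-3-(trimethylsilyloxy)octa-1,3,6-triene | CO/C=C/C(O[Si](C)(C)C)=C/CC=C(C)C
A6 | alternative 3 | (1E)-1-methoxy-1-[7-(methoxymethoxy)-2,2-dimethyl-2H-chromen-6-yl]pent-1-en-4-yn-3-one | C#CC(=O)/C=C(/OC)c1cc2C=CC(C)(C)Oc2cc1OCOC
A7 | alternative 3 | (2E)-1-[4-hydroxy-3-(3-methylbut-2-enyl)phenyl]-3-methoxy-3-[7-(methoxymethoxy)-2,2-dimethyl-2H-chromen-6-yl]prop-2-en-1-one | CC(C)=CCc1cc(C(=O)/C=C(/OC)c2cc3C=CC(C)(C)Oc3cc2OCOC)ccc1O
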